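**Retrosynthetic overview**
- The benzylic alcohol comes from a chemoselective NaBH4 reduction of a ring B aryl aldehyde, leaving the methyl ester untouched.
- The diaryl ether C–O bond comes from a CuI-catalysed Ullmann O-arylation of a ring B salicylaldehyde phenol with a ring A ortho-bromobenzoate.
- The ring B C-prenyl group comes from a Stille coupling of an aryl bromide, and the ring B O-prenyl group from regioselective alkylation of a catechol dianion.
- The ring B bromide and catechol come from para-selective bromination and Cu-mediated hydroxylation of a bought bromosalicylaldehyde.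
- No ring is formed: both benzene rings are bought intact, ring B is elaborated first, ring A second, and the two are then joined.

Assumption: the target has no stereocentre, no stereogenic double bond and a freely rotating diaryl ether axis, so it is achiral and "single enantiomer" needs no stereocontrol.

**Step 1**
Reactants: 1 3-bromo-2-hydroxy-5-methoxybenzaldehyde
Product: 2 2,3-dihydroxy-5-methoxybenzaldehyde
Conditions: NaOH (8% aq), Cu powder (cat.), reflux, N2; then HCl
Reagents that add atoms: sodium hydroxide [Na+].[OH-]
Why: Ullmann-type copper-mediated hydroxylation of an aryl bromide ortho to a phenoxide, the same situation as the classical conversion of 5-bromovanillin into 5-hydroxyvanillin; no stereocentre is involved.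

**Step 2**
Reactants: 2 2,3-dihydroxy-5-methoxybenzaldehyde
Product: 3 6-bromo-2,3-dihydroxy-5-methoxybenzaldehyde
Conditions: Br2 (1.0 equiv), NaOAc, AcOH, 15 °C to rt
Reagents that add atoms: bromine BrBr
Why: Electrophilic aromatic bromination goes to C6, the only free position para to a hydroxyl and ortho to the methoxy group, whereas C4 is flanked by two oxygen substituents (3,5-dimethoxybenzaldehyde likewise brominates at C2).

**Step 3**
Reactants: 3 6-bromo-2,3-dihydroxy-5-methoxybenzaldehyde
Product: 5 6-bromo-2-hydroxy-5-methoxy-3-(3-methylbut-2-enyloxy)benzaldehyde, via disodium catecholate dianion 4 (not isolated)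
Conditions: NaH (2.1 equiv), DMSO, rt; then prenyl bromide (1.0 equiv), rt; then aq. HCl
Reagents that add atoms: prenyl bromide (1-bromo-3-methylbut-2-ene) CC(C)=CCBr
Why: Williamson ether synthesis on the dianion: the 2-phenoxide is stabilised and chelated by the ortho formyl group, so the more basic 3-phenoxide takes the single equivalent of allylic bromide by SN2.

**Step 4**
Reactants: 5 6-bromo-2-hydroxy-5-methoxy-3-(3-methylbut-2-enyloxy)benzaldehyde
Product: 6 2-hydroxy-5-methoxy-6-(3-methylbut-2-enyl)-3-(3-methylbut-2-enyloxy)benzaldehyde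
Conditions: tributyl(3-methylbut-2-enyl)stannane (1.5 equiv), Pd(PPh3)4 (10 mol %), DMF, 95 °C, Ar
Reagents that add atoms: tributyl(3-methylbut-2-enyl)stannane CCCC[Sn](CCCC)(CCCC)CC=C(C)C
Why: Stille cross-coupling: zerovalent palladium inserts into the C–Br bond activated by the ortho formyl group, and the prenylstannane delivers its allyl unit mainly through the unsubstituted terminus to give the linear prenyl arene.

**Step 5**
Reactants: 7 methyl 2-bromo-6-hydroxybenzoate
Product: 8 methyl 2-bromo-6-(3-methylbut-2-enyloxy)benzoate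
Conditions: prenyl bromide (1.2 equiv), K2CO3, DMF, rt
Reagents that add atoms: prenyl bromide (1-bromo-3-methylbut-2-ene) CC(C)=CCBr
Why: Williamson ether synthesis (SN2) of the salicylate phenol with a reactive allylic bromide; the aryl bromide and the ester are inert.

**Step 6**
Reactants: 6 2-hydroxy-5-methoxy-6-(3-methylbut-2-enyl)-3-(3-methylbut-2-enyloxy)benzaldehyde; 8 methyl 2-bromo-6-(3-methylbut-2-enyloxy)benzoate
Product: 9 methyl 2-[2-formyl-4-methoxy-3-(3-methylbut-2-enyl)-6-(3-methylbut-2-enyloxy)phenoxy]-6-(3-methylbut-2-enyloxy)benzoate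
Conditions: CuI (20 mol %), picolinic acid (40 mol %), K3PO4 (2 equiv), DMSO, 90 °C, Ar
Reagents that add atoms: none
Why: Ullmann diaryl ether synthesis: the picolinate complex of monovalent copper couples hindered phenoxides, the ortho ester of 8 accelerates insertion into the C–Br bond, and 90 °C is well below the Claisen threshold of the prenyl ethers.

**Step 7**
Reactants: 9 methyl 2-[2-formyl-4-methoxy-3-(3-methylbut-2-enyl)-6-(3-methylbut-2-enyloxy)phenoxy]-6-(3-methylbut-2-enyloxy)benzoate
Product: 10 methyl 2-[2-(hydroxymethyl)-4-methoxy-3-(3-methylbut-2-enyl)-6-(3-methylbut-2-enyloxy)phenoxy]-6-(3-methylbut-2-enyloxy)benzoate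
Conditions: NaBH4 (1 equiv), MeOH/THF, 0 °C; aq. NH4Cl
Reagents that add atoms: none
Why: Chemoselective hydride reduction: NaBH4 reduces the aryl aldehyde within minutes while the hindered methyl 2,6-dioxybenzoate and the three trisubstituted alkenes are untouched; no stereocentre is formed.

**Compound list**
1 | 3-bromo-2-hydroxy-5-methoxybenzaldehyde | O=Cc1cc(OC)cc(Br)c1O | starting material
2 | 2,3-dihydroxy-5-methoxybenzaldehyde | O=Cc1cc(OC)cc(O)c1O | intermediate
3 | 6-bromo-2,3-dihydroxy-5-methoxybenzaldehyde | O=Cc1c(Br)c(OC)cc(O)c1O | intermediate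
4 | disodium 4-bromo-3-formyl-5-methoxybenzene-1,2-diolate (catecholate dianion of 3) | O=Cc1c(Br)c(OC)cc([O-])c1[O-].[Na+].[Na+] | intermediate
5 | 6-bromo-2-hydroxy-5-methoxy-3-(3-methylbut-2-enyloxy)benzaldehyde | O=Cc1c(Br)c(OC)cc(OCC=C(C)C)c1O | intermediate
6 | 2-hydroxy-5-methoxy-6-(3-methylbut-2-enyl)-3-(3-methylbut-2-enyloxy)benzaldehyde | O=Cc1c(CC=C(C)C)c(OC)cc(OCC=C(C)C)c1O | intermediate
7 | methyl 2-bromo-6-hydroxybenzoate | COC(=O)c1c(O)cccc1Br | starting material
8 | methyl 2-bromo-6-(3-methylbut-2-enyloxy)benzoate | COC(=O)c1c(OCC=C(C)C)cccc1Br | intermediate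
9 | methyl 2-[2-formyl-4-methoxy-3-(3-methylbut-2-enyl)-6-(3-methylbut-2-enyloxy)phenoxy]-6-(3-methylbut-2-enyloxy)benzoate | COC(=O)c1c(OCC=C(C)C)cccc1Oc1c(OCC=C(C)C)cc(OC)c(CC=C(C)C)c1C=O | intermediate
10 | methyl 2-[2-(hydroxymethyl)-4-methoxy-3-(3-methylbut-2-enyl)-6-(3-methylbut-2-enyloxy)phenoxy]-6-(3-methylbut-2-enyloxy)benzoate | COC(=O)c1c(OCC=C(C)C)cccc1Oc1c(OCC=C(C)C)cc(OC)c(CC=C(C)C)c1CO | target

**Step count**
Total steps: 7. Longest linear sequence: 6 steps (steps 1, 2, 3, 4, 6, 7; step 5 is the one-step side branch for ring A).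

**Steps most likely to fail, with fallbacks**

Step 6, the copper-catalysed O-arylation. The phenol 6 is flanked by a formyl and a prenyloxy group and may chelate the copper, and the ester-bearing bromide 8 is less reactive than an iodide. The fallback sets out from 8 and uses the much stronger ortho-carboxylate effect of the free acid. Saponify 8 (KOH, MeOH/H2O, reflux) to 2-bromo-6-(3-methylbut-2-enyloxy)benzoic acid F1. Couple F1 with 6 in a carboxylate-directed Ullmann condensation (Cu powder and CuI, 10 mol % each, K2CO3, DMF, 110 °C) to give 2-[2-formyl-4-methoxy-3-(3-methylbut-2-enyl)-6-(3-methylbut-2-enyloxy)phenoxy]-6-(3-methylbut-2-enyloxy)benzoic acid F2. Methylating the carboxylate (MeI, K2CO3, DMF, rt) comes back to the route at 9.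

Step 4, the Stille prenylation. The bromide is flanked on both sides, prenylstannanes transmetalate slowly and can give some branched (reverse-prenyl) product, and the long heating exposes the aryl prenyl ether to palladium. The fallback sets out from 5 and splits the task in two. A fast Stille coupling with allyltributylstannane (Pd(PPh3)4, toluene, 90 °C) gives 2-hydroxy-5-methoxy-3-(3-methylbut-2-enyloxy)-6-(prop-2-enyl)benzaldehyde F3. Olefin cross-metathesis of F3 with excess 2-methyl-2-butene (second-generation Grubbs catalyst, 5 mol %, CH2Cl2, 40 °C) turns the terminal allyl group into the prenyl group; the existing trisubstituted prenyl ether is essentially a spectator. This comes back to the route at 6.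

Step 3, the regioselective mono-O-prenylation. Over-alkylation or attack at the 2-oxygen would erode the yield. The fallback sets out from 3 and separates alkylation from selection. Alkylate both hydroxyls (prenyl bromide 2.5 equiv, K2CO3, DMF, rt) to give 6-bromo-5-methoxy-2,3-bis(3-methylbut-2-enyloxy)benzaldehyde F4. Then cleave only the ether ortho to the formyl group by chelation-controlled dealkylation with MgBr2·OEt2 (toluene/Et2O, rt), by analogy with ortho-carbonyl debenzylation. This comes back to the route at 5.

**Further compounds**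
F1 | step 6 | 2-bromo-6-(3-methylbut-2-enyloxy)benzoic acid | OC(=O)c1c(OCC=C(C)C)cccc1Br
F2 | step 6 | 2-[2-formyl-4-methoxy-3-(3-methylbut-2-enyl)-6-(3-methylbut-2-enyloxy)phenoxy]-6-(3-methylbut-2-enyloxy)benzoic acid | OC(=O)c1c(OCC=C(C)C)cccc1Oc1c(OCC=C(C)C)cc(OC)c(CC=C(C)C)c1C=O
F3 | step 4 | 2-hydroxy-5-methoxy-3-(3-methylbut-2-enyloxy)-6-(prop-2-enyl)benzaldehyde | O=Cc1c(CC=C)c(OC)cc(OCC=C(C)C)c1O
F4 | step 3 | 6-bromo-5-methoxy-2,3-bis(3-methylbut-2-enyloxy)benzaldehyde | O=Cc1c(Br)c(OC)cc(OCC=C(C)C)c1OCC=C(C)C
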